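**Plan**

1. Numbering (carotane): cyclopentane C1 (quaternary, CH3)–C2 (OAc)–C3H2–C4 (OH, iPr)–C5 (H); cycloheptene C5–C6 (veratroate)–C7H2–C8(CH3)=C9–C10 (OAc)–C1.
2. Retrosynthesis: the three esters and the C4 isopropyl group come off first (C4 ketone, O2/O10 tied as a di-tert-butylsilylene, O6 silylated); then C1–C5 and C2–C3 are cut together, which opens both rings to one acyclic chain; the chain is cut at C4–C5=C6 (cross-metathesis, epoxidation), C10–C1 (aldol) and the C8 methyl (carbocupration).
3. Enabling feature: in the cyclopentane the middle carbon C4 of the C3–C4–C5 unit and C2 both carry oxygen, and C6 next to C5 carries oxygen. C3–C4–C5 can therefore arrive as a 2-siloxyallyl cation released from a C5–C6 epoxide, and C1=C2 as an enol ether. O2 and O10 flank quaternary C1 as a 1,3-diol, so this enol ether can be locked in a six-membered silylene ring (temporary ring, cleaved in step 16).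
4. Forward order: acyclic epoxy enol silane → one step closes the cycloheptene (C1–C5) and the cyclopentanone (C2–C3) → isopropyl at C4 → veratroate at O6 → silylene off → diacetate.
5. Stereochemistry: C10 from an Evans syn aldol; C6 and C5 from a catalyst-controlled trans epoxide (C6 retained, C5 inverted); C1 and C2 relayed from C10 by the silylene ring and the tether; C4 by addition anti to C6 and the C1 methyl; the cis C8=C9 olefin from syn carbocupration.

Key step: step 12

Remark: the lanthanum–(S)-BINOL catalyst of step 10 is assumed to give the (2R,3S) epoxide by analogy with other (E)-alkenyl ketones; the antipodal ligand would be used if the opposite sense were found.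

**Route**

Step 1
Reactants: 1 methyl propiolate; 2 allyl bromide
Product: 3 methyl hex-5-en-2-ynoate
Conditions: CuI (10 mol %), K2CO3, Bu4NI (10 mol %), DMF, rt
Reagents that add atoms: none
Why: the copper acetylide formed under mild carbonate base is allylated by allyl bromide (copper-mediated alkyne–allyl halide coupling), which should give the skipped enyne without touching the ester.

Step 2
Reactants: 3 methyl hex-5-en-2-ynoate
Product: 4 methyl (2Z)-3-methylhexa-2,5-dienoate
Conditions: Me2CuLi (from MeLi and CuI), THF, −78 °C; then sat. aq. NH4Cl at −78 °C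
Reagents that add atoms: lithium dimethylcuprate, [Li+].C[Cu-]C
Why: syn carbocupration of the ynoate and protonation of the alkenylcuprate with retention place the new methyl group cis to hydrogen, so the allyl chain and the ester end up cis (2Z), as the later ring olefin C8=C9 requires.

Step 3
Reactants: 4 methyl (2Z)-3-methylhexa-2,5-dienoate
Product: 5 (2Z)-3-methylhexa-2,5-dien-1-ol
Conditions: iBu2AlH (2.2 equiv), CH2Cl2, −78 °C; Rochelle salt work-up
Reagents that add atoms: none
Why: 1,2-reduction of the enoate with the aluminium hydride should give the allylic alcohol without isomerising the trisubstituted olefin.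

Step 4
Reactants: 5 (2Z)-3-methylhexa-2,5-dien-1-ol
Product: 6 (2Z)-3-methylhexa-2,5-dienal
Conditions: MnO2 (excess), CH2Cl2, rt, dark
Reagents that add atoms: none
Why: allylic alcohol oxidation with MnO2 is neutral and heterogeneous, which should preserve the Z olefin and the skipped diene.

Step 5
Reactants: 6 (2Z)-3-methylhexa-2,5-dienal; 7 (4S)-4-benzyl-3-propanoyl-1,3-oxazolidin-2-one
Product: 8 (4S)-4-benzyl-3-[(2S,3R,4Z)-3-hydroxy-2,5-dimethylocta-4,7-dienoyl]-1,3-oxazolidin-2-one
Conditions: 7 with Bu2BOTf, iPr2NEt, CH2Cl2, 0 °C; then 6, −78 → 0 °C; then pH 7 buffer, MeOH, H2O2, 0 °C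
Reagents that add atoms: none
Why: Evans syn aldol reaction, in which the (Z)-boron enolate of the (S)-benzyl oxazolidinone adds through a closed chair transition state and sets the carbinol carbon (the future C10) as R, the adjacent methyl stereocentre being erased in step 8.

Step 6
Reactants: 8 (4S)-4-benzyl-3-[(2S,3R,4Z)-3-hydroxy-2,5-dimethylocta-4,7-dienoyl]-1,3-oxazolidin-2-one
Product: 9 (2R,3R,4Z)-2,5-dimethylocta-4,7-diene-1,3-diol
Conditions: LiBH4, MeOH (1 equiv), Et2O, 0 °C
Reagents that add atoms: none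
Why: reductive cleavage of the imide with LiBH4 should release the 1,3-diol and the auxiliary without affecting the olefins.

Step 7
Reactants: 9 (2R,3R,4Z)-2,5-dimethylocta-4,7-diene-1,3-diol
Product: 10 (2S,3R,4Z)-3-hydroxy-2,5-dimethylocta-4,7-dienal
Conditions: TEMPO (10 mol %), PhI(OAc)2, CH2Cl2, rt; crude product used at once
Reagents that add atoms: none
Why: the oxoammonium-mediated oxidation is selective for the primary over the secondary allylic hydroxyl and should give the β-hydroxy aldehyde, whose α-epimerisation is of no consequence.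

Step 8
Reactants: 10 (2S,3R,4Z)-3-hydroxy-2,5-dimethylocta-4,7-dienal
Product: 11 (4R)-2,2-di-tert-butyl-5-methyl-4-[(1Z)-2-methylpenta-1,4-dien-1-yl]-4H-1,3,2-dioxasiline
Conditions: tBu2Si(OTf)2, Et3N, CH2Cl2, 0 °C → rt
Reagents that add atoms: di-tert-butylsilyl bis(trifluoromethanesulfonate), CC(C)(C)[Si](OS(=O)(=O)C(F)(F)F)(OS(=O)(=O)C(F)(F)F)C(C)(C)C
Why: the bis-triflate silylates the carbinol and then, held next to the aldehyde, silylates its enol oxygen (silyl triflate/amine enol silylation), so the six-membered ring fixes the enol ether geometry with O2 cis to C10 and erases the α-stereocentre.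

Step 9
Reactants: 11 (4R)-2,2-di-tert-butyl-5-methyl-4-[(1Z)-2-methylpenta-1,4-dien-1-yl]-4H-1,3,2-dioxasiline; 12 but-3-en-2-one
Product: 13 (3E,6Z)-7-[(4R)-2,2-di-tert-butyl-5-methyl-4H-1,3,2-dioxasilin-4-yl]-6-methylhepta-3,6-dien-2-one
Conditions: second-generation Hoveyda–Grubbs catalyst (5 mol %), 12 (3 equiv), CH2Cl2, 40 °C
Reagents that add atoms: none
Why: olefin cross-metathesis of the terminal monosubstituted olefin with the electron-poor enone partner is E-selective and should leave the trisubstituted olefin and the hindered cyclic enol ether untouched.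

Step 10
Reactants: 13 (3E,6Z)-7-[(4R)-2,2-di-tert-butyl-5-methyl-4H-1,3,2-dioxasilin-4-yl]-6-methylhepta-3,6-dien-2-one
Product: 14 1-[(2R,3S)-3-{(2Z)-3-[(4R)-2,2-di-tert-butyl-5-methyl-4H-1,3,2-dioxasilin-4-yl]-2-methylprop-2-en-1-yl}oxiran-2-yl]ethan-1-one
Conditions: La(OiPr)3 (10 mol %), (S)-BINOL (10 mol %), Ph3AsO (10 mol %), tBuOOH (decane), 4 Å molecular sieves, THF, rt
Reagents that add atoms: tert-butyl hydroperoxide, CC(C)(C)OO
Why: catalytic asymmetric nucleophilic (Weitz–Scheffer-type) epoxidation of the (E)-enone is stereospecific for the trans epoxide and catalyst-controlled for the (2R,3S) configuration (C5 R, C6 S), while the electron-rich enol ether and the isolated olefin are inert to the nucleophilic peroxide.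

Step 11
Reactants: 14 1-[(2R,3S)-3-{(2Z)-3-[(4R)-2,2-di-tert-butyl-5-methyl-4H-1,3,2-dioxasilin-4-yl]-2-methylprop-2-en-1-yl}oxiran-2-yl]ethan-1-one
Product: 15 triethyl({1-[(2R,3S)-3-{(2Z)-3-[(4R)-2,2-di-tert-butyl-5-methyl-4H-1,3,2-dioxasilin-4-yl]-2-methylprop-2-en-1-yl}oxiran-2-yl]ethenyl}oxy)silane
Conditions: LiN(SiMe3)2, Et3SiCl, Et3N, THF, −78 °C (in situ quench)
Reagents that add atoms: chlorotriethylsilane, CC[Si](Cl)(CC)CC
Why: kinetic deprotonation of the methyl ketone (the epoxide α-hydrogen is not removed) with in situ O-silylation should give the terminal enol silane (enol silane formation).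

Step 12
Reactants: 15 triethyl({1-[(2R,3S)-3-{(2Z)-3-[(4R)-2,2-di-tert-butyl-5-methyl-4H-1,3,2-dioxasilin-4-yl]-2-methylprop-2-en-1-yl}oxiran-2-yl]ethenyl}oxy)silane
Product: 17 trans-fused tricyclic ketone (1R,2S,5S,6S,10R)-2,10-O-(di-tert-butylsilanediyl)-2,10-dihydroxy-1,8-dimethyl-6-(triethylsilyloxy)bicyclo[5.3.0]dec-8-en-4-one (target numbering), via cyclic silyloxocarbenium triflate 16 (not isolated)
Conditions: Et3SiOTf (0.2 equiv), 2,6-di-tert-butyl-4-methylpyridine (0.3 equiv), CH2Cl2, −78 °C
Reagents that add atoms: none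
Why: Proposed new method: silylation of the epoxide oxygen by Et3SiOTf lets the C5–O bond ionise with help from the adjacent enol silane (incipient 2-siloxyallyl cation), the tethered enol ether carbon C1 attacks C5 anti to the departing oxygen, and the cyclic silyloxocarbenium ion 16 is captured at C2 by the enol silane carbon C3 with release of Et3SiOTf, which makes the step catalytic and leaves the triethylsilyl group on O6; the closest known reaction types are the silyl triflate-catalysed (4+3) cycloadditions of epoxy enol silanes with tethered dienes, which transfer the epoxide configuration, and the (3+2) cyclopentanone annulation of 2-siloxyallyl cations with enol silyl ethers. The seven-membered ring closes by 7-endo opening of the epoxide at C5 (6-exo attack at C6 is disfavoured because only C5 is conjugated with the enol silane), and the five-membered ring by 5-(enolendo)-exo-trig addition of C3 to the C2 oxocarbenium ion, the closure common to oxyallyl (3+2) annulations. C5 is set by inversion at the epoxide carbon and C6 is carried over unchanged; C1 is set by C10, because the four-carbon tether from C10 can deliver C5 only to the face of the dioxasiline ring on which C9 stands; C2 follows from C1, because the oxocarbenium carbon is held in the six-membered silylene ring and can only be attacked from the side of the C5 arm, which places O2 cis to C10. The required trans ring fusion is therefore fixed by pairing the (2R,3S) epoxide with the (4R) dioxasiline, and it should be reached through a transition state in which C6 lies syn to the siloxy group and the dioxasiline ring points away from it. The step needs ionisation of the epoxide in preference to the allylic C10–O bond, attack by the enol ether in preference to the C8=C9 olefin, and C- over O-closure; the first is secured because the C10–O bond is endocyclic, lies near the nodal plane of the enol ether and belongs to a hindered, weakly basic silyl ether, the second by the far higher nucleophilicity of the enol ether, and the third by the silyl group that stays on O4 until the ring is closed.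

Step 13
Reactants: 17 trans-fused tricyclic ketone (1R,2S,5S,6S,10R)-2,10-O-(di-tert-butylsilanediyl)-2,10-dihydroxy-1,8-dimethyl-6-(triethylsilyloxy)bicyclo[5.3.0]dec-8-en-4-one
Product: 18 (1R,2S,4R,5S,6S,10R)-2,10-O-(di-tert-butylsilanediyl)-6-O-(triethylsilyl)carot-8-ene-2,4,6,10-tetrol
Conditions: iPrMgCl, CeCl3 (anhydrous), THF, −78 → −40 °C; then sat. aq. NH4Cl
Reagents that add atoms: isopropylmagnesium chloride, CC(C)[Mg]Cl
Why: organocerium addition to the enolisable cyclopentanone (which suppresses enolisation and β-elimination) is expected on the face opposite the C6 substituent on C5 and the angular C1 methyl, which places the isopropyl group cis to H5 and the hydroxyl cis to the C1 methyl (4R).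

Step 14
Reactants: 18 (1R,2S,4R,5S,6S,10R)-2,10-O-(di-tert-butylsilanediyl)-6-O-(triethylsilyl)carot-8-ene-2,4,6,10-tetrol
Product: 19 (1R,2S,4R,5S,6S,10R)-2,10-O-(di-tert-butylsilanediyl)carot-8-ene-2,4,6,10-tetrol
Conditions: PPTS (cat.), MeOH/CH2Cl2, 0 °C
Reagents that add atoms: none
Why: mild acid-catalysed methanolysis should cleave the secondary triethylsilyl ether selectively, the six-membered di-tert-butylsilylene ring being far more stable to these conditions.

Step 15
Reactants: 19 (1R,2S,4R,5S,6S,10R)-2,10-O-(di-tert-butylsilanediyl)carot-8-ene-2,4,6,10-tetrol; 20 3,4-dimethoxybenzoyl chloride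
Product: 21 (1R,2S,4R,5S,6S,10R)-2,10-O-(di-tert-butylsilanediyl)-6-O-(3,4-dimethoxybenzoyl)carot-8-ene-2,4,6,10-tetrol
Conditions: Et3N, DMAP, CH2Cl2, rt
Reagents that add atoms: none
Why: DMAP-catalysed acylation should esterify the secondary C6 hydroxyl only, the tertiary C4 hydroxyl being unreactive under these conditions.

Step 16
Reactants: 21 (1R,2S,4R,5S,6S,10R)-2,10-O-(di-tert-butylsilanediyl)-6-O-(3,4-dimethoxybenzoyl)carot-8-ene-2,4,6,10-tetrol
Product: 22 (1R,2S,4R,5S,6S,10R)-6-O-(3,4-dimethoxybenzoyl)carot-8-ene-2,4,6,10-tetrol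
Conditions: HF·pyridine, pyridine, THF, 0 °C
Reagents that add atoms: none
Why: buffered fluoride cleaves the di-tert-butylsilylene (the temporary ring) under conditions that should neither cleave nor shift the aryl ester.

Step 17
Reactants: 22 (1R,2S,4R,5S,6S,10R)-6-O-(3,4-dimethoxybenzoyl)carot-8-ene-2,4,6,10-tetrol
Product: 23 (1R,2S,4R,5S,6S,10R)-2,10-di-O-acetyl-6-O-(3,4-dimethoxybenzoyl)carot-8-ene-2,4,6,10-tetrol (CNP0320758.1)
Conditions: Ac2O, pyridine, DMAP (cat.), CH2Cl2, 0 °C → rt
Reagents that add atoms: acetic anhydride, CC(=O)OC(C)=O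
Why: acetylation of the two secondary hydroxyls at C2 and C10 should leave the hindered tertiary C4 hydroxyl free and give the target.

**Compound list**

(carotane = 4-isopropyl-1,8-dimethylbicyclo[5.3.0]decane, numbered as in the plan)

1 | methyl propiolate | C#CC(=O)OC | starting material
2 | allyl bromide | C=CCBr | starting material
3 | methyl hex-5-en-2-ynoate | C=CCC#CC(=O)OC | intermediate
4 | methyl (2Z)-3-methylhexa-2,5-dienoate | CC(/CC=C)=C/C(=O)OC | intermediate
5 | (2Z)-3-methylhexa-2,5-dien-1-ol | CC(/CC=C)=C/CO | intermediate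
6 | (2Z)-3-methylhexa-2,5-dienal | CC(/CC=C)=C/C=O | intermediate
7 | (4S)-4-benzyl-3-propanoyl-1,3-oxazolidin-2-one | CCC(=O)N1[C@@H](Cc2ccccc2)COC1=O | starting material
8 | (4S)-4-benzyl-3-[(2S,3R,4Z)-3-hydroxy-2,5-dimethylocta-4,7-dienoyl]-1,3-oxazolidin-2-one | CC(/CC=C)=C/[C@@H](O)[C@H](C)C(=O)N1[C@@H](Cc2ccccc2)COC1=O | intermediate
9 | (2R,3R,4Z)-2,5-dimethylocta-4,7-diene-1,3-diol | CC(/CC=C)=C/[C@@H](O)[C@H](C)CO | intermediate
10 | (2S,3R,4Z)-3-hydroxy-2,5-dimethylocta-4,7-dienal | CC(/CC=C)=C/[C@@H](O)[C@H](C)C=O | intermediate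
11 | (4R)-2,2-di-tert-butyl-5-methyl-4-[(1Z)-2-methylpenta-1,4-dien-1-yl]-4H-1,3,2-dioxasiline | CC(/CC=C)=C/[C@H]1O[Si](C(C)(C)C)(C(C)(C)C)OC=C1C | intermediate
12 | but-3-en-2-one | CC(=O)C=C | starting material
13 | (3E,6Z)-7-[(4R)-2,2-di-tert-butyl-5-methyl-4H-1,3,2-dioxasilin-4-yl]-6-methylhepta-3,6-dien-2-one | CC(/C/C=C/C(C)=O)=C/[C@H]1O[Si](C(C)(C)C)(C(C)(C)C)OC=C1C | intermediate
14 | 1-[(2R,3S)-3-{(2Z)-3-[(4R)-2,2-di-tert-butyl-5-methyl-4H-1,3,2-dioxasilin-4-yl]-2-methylprop-2-en-1-yl}oxiran-2-yl]ethan-1-one | CC(/C[C@@H]2O[C@H]2C(C)=O)=C/[C@H]1O[Si](C(C)(C)C)(C(C)(C)C)OC=C1C | intermediate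
15 | triethyl({1-[(2R,3S)-3-{(2Z)-3-[(4R)-2,2-di-tert-butyl-5-methyl-4H-1,3,2-dioxasilin-4-yl]-2-methylprop-2-en-1-yl}oxiran-2-yl]ethenyl}oxy)silane | CC(/C[C@@H]2O[C@H]2C(=C)O[Si](CC)(CC)CC)=C/[C@H]1O[Si](C(C)(C)C)(C(C)(C)C)OC=C1C | intermediate
16 | cyclic silyloxocarbenium triflate (C1–C5 bond formed, enol silane intact, O6 silylated) | C=C(O[Si](CC)(CC)CC)[C@@H]2[C@@H](O[Si](CC)(CC)CC)CC(C)=C[C@H]3O[Si](C(C)(C)C)(C(C)(C)C)[O+]=C[C@@]23C.[O-]S(=O)(=O)C(F)(F)F | intermediate
17 | (1R,2S,5S,6S,10R)-2,10-O-(di-tert-butylsilanediyl)-2,10-dihydroxy-1,8-dimethyl-6-(triethylsilyloxy)bicyclo[5.3.0]dec-8-en-4-one (target numbering) | CC[Si](CC)(CC)O[C@H]2CC(C)=C[C@@H](O[Si]4(C(C)(C)C)C(C)(C)C)[C@@]3(C)[C@@H](O4)CC(=O)[C@H]23 | intermediate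
18 | (1R,2S,4R,5S,6S,10R)-2,10-O-(di-tert-butylsilanediyl)-6-O-(triethylsilyl)carot-8-ene-2,4,6,10-tetrol | CC[Si](CC)(CC)O[C@H]2CC(C)=C[C@@H](O[Si]4(C(C)(C)C)C(C)(C)C)[C@@]3(C)[C@@H](O4)C[C@@](O)(C(C)C)[C@H]23 | intermediate
19 | (1R,2S,4R,5S,6S,10R)-2,10-O-(di-tert-butylsilanediyl)carot-8-ene-2,4,6,10-tetrol | O[C@H]2CC(C)=C[C@@H](O[Si]4(C(C)(C)C)C(C)(C)C)[C@@]3(C)[C@@H](O4)C[C@@](O)(C(C)C)[C@H]23 | intermediate
20 | 3,4-dimethoxybenzoyl chloride | COc1ccc(C(Cl)=O)cc1OC | starting material
21 | (1R,2S,4R,5S,6S,10R)-2,10-O-(di-tert-butylsilanediyl)-6-O-(3,4-dimethoxybenzoyl)carot-8-ene-2,4,6,10-tetrol | COc1ccc(C(=O)O[C@H]2CC(C)=C[C@@H](O[Si]4(C(C)(C)C)C(C)(C)C)[C@@]3(C)[C@@H](O4)C[C@@](O)(C(C)C)[C@H]23)cc1OC | intermediate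
22 | (1R,2S,4R,5S,6S,10R)-6-O-(3,4-dimethoxybenzoyl)carot-8-ene-2,4,6,10-tetrol | COc1ccc(C(=O)O[C@H]2CC(C)=C[C@@H](O)[C@@]3(C)[C@@H](O)C[C@@](O)(C(C)C)[C@H]23)cc1OC | intermediate
23 | (1R,2S,4R,5S,6S,10R)-2,10-di-O-acetyl-6-O-(3,4-dimethoxybenzoyl)carot-8-ene-2,4,6,10-tetrol | COc1ccc(C(=O)O[C@H]2CC(C)=C[C@@H](OC(C)=O)[C@@]3(C)[C@@H](OC(C)=O)C[C@@](O)(C(C)C)[C@H]23)cc1OC | target

**Step count and risks**

Total step count: 17. Longest linear sequence: 17 steps (1 → 23).

Steps most likely to fail:

1. Step 12 (Proposed new method). The silyl triflate may ionise the silylene enol ether or the allylic C10–O bond instead of the epoxide, or the cation at C5 may be lost by hydride shift or elimination before the C–C bond forms. The fallback uses known chemistry, sets out from 14 and comes back at 17. The epoxy ketone would be opened at the α-carbon with MgBr2·OEt2 to the anti bromohydrin (3S,4S,6Z)-3-bromo-7-[(4R)-2,2-di-tert-butyl-5-methyl-4H-1,3,2-dioxasilin-4-yl]-4-hydroxy-6-methylhept-6-en-2-one F1. Silylation (Et3SiCl, imidazole, DMF) would give the α-bromo β-silyloxy ketone (3S,4S,6Z)-3-bromo-7-[(4R)-2,2-di-tert-butyl-5-methyl-4H-1,3,2-dioxasilin-4-yl]-6-methyl-4-(triethylsilyloxy)hept-6-en-2-one F2. Treatment of F2 with Et3N in 2,2,2-trifluoroethanol would enolise the ketone towards its methyl group and expel bromide, the established Lewis-acid-free entry to oxyallyl cations from α-halo ketones, whose capture by electron-rich π-nucleophiles and (3+2) annulation to cyclopentanones are known. Closure on the tethered enol ether would return 17. In this variant C5 is no longer set by the epoxide but by the preference of the planar cation for the transition state described in step 12.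

2. Step 10. The basic peroxide system may move the enone double bond into conjugation with C8=C9 through the doubly allylic C7 methylene, or the catalyst may give poor facial control. The fallback sets out from 13 and comes back at 14. Corey–Bakshi–Shibata reduction ((R)-2-methyl-CBS-oxazaborolidine, catecholborane, toluene, −78 °C) would give (2S,3E,6Z)-7-[(4R)-2,2-di-tert-butyl-5-methyl-4H-1,3,2-dioxasilin-4-yl]-6-methylhepta-3,6-dien-2-ol F3. Matched Sharpless asymmetric epoxidation (Ti(OiPr)4, L-(+)-diisopropyl tartrate, tBuOOH, 4 Å molecular sieves, CH2Cl2, −20 °C) would give the erythro epoxy alcohol (1S)-1-[(2S,3S)-3-{(2Z)-3-[(4R)-2,2-di-tert-butyl-5-methyl-4H-1,3,2-dioxasilin-4-yl]-2-methylprop-2-en-1-yl}oxiran-2-yl]ethan-1-ol F4. Dess–Martin oxidation buffered with NaHCO3 would then give 14. The epoxide is formed under non-basic, reagent-controlled conditions and the carbinol stereocentre is erased at the end.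

3. Step 13. The branched organometallic may reduce the ketone by β-hydride transfer, or enolise it with β-elimination of a silyloxy group or retro-aldol opening. The fallback sets out from 17 and comes back at 18. Addition of 2-propenylmagnesium bromide with CeCl3, an sp2 nucleophile without transferable β-hydrogens, would give the isopropenyl carbinol (1R,2S,4S,5S,6S,10R)-2,10-O-(di-tert-butylsilanediyl)-1,8-dimethyl-4-(prop-1-en-2-yl)-6-(triethylsilyloxy)bicyclo[5.3.0]dec-8-ene-2,4,10-triol F5. Hydrogenation of its 1,1-disubstituted olefin with RhCl(PPh3)3 and H2 in benzene, which spares the trisubstituted ring olefin, would give 18.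

**Further compounds**

F1 | step 12 | (3S,4S,6Z)-3-bromo-7-[(4R)-2,2-di-tert-butyl-5-methyl-4H-1,3,2-dioxasilin-4-yl]-4-hydroxy-6-methylhept-6-en-2-one | CC(/C[C@H](O)[C@H](Br)C(C)=O)=C/[C@H]1O[Si](C(C)(C)C)(C(C)(C)C)OC=C1C
F2 | step 12 | (3S,4S,6Z)-3-bromo-7-[(4R)-2,2-di-tert-butyl-5-methyl-4H-1,3,2-dioxasilin-4-yl]-6-methyl-4-(triethylsilyloxy)hept-6-en-2-one | CC(/C[C@H](O[Si](CC)(CC)CC)[C@H](Br)C(C)=O)=C/[C@H]1O[Si](C(C)(C)C)(C(C)(C)C)OC=C1C
F3 | step 10 | (2S,3E,6Z)-7-[(4R)-2,2-di-tert-butyl-5-methyl-4H-1,3,2-dioxasilin-4-yl]-6-methylhepta-3,6-dien-2-ol | CC(/C/C=C/[C@H](C)O)=C/[C@H]1O[Si](C(C)(C)C)(C(C)(C)C)OC=C1C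
F4 | step 10 | (1S)-1-[(2S,3S)-3-{(2Z)-3-[(4R)-2,2-di-tert-butyl-5-methyl-4H-1,3,2-dioxasilin-4-yl]-2-methylprop-2-en-1-yl}oxiran-2-yl]ethan-1-ol | CC(/C[C@@H]2O[C@H]2[C@H](C)O)=C/[C@H]1O[Si](C(C)(C)C)(C(C)(C)C)OC=C1C
F5 | step 13 | (1R,2S,4S,5S,6S,10R)-2,10-O-(di-tert-butylsilanediyl)-1,8-dimethyl-4-(prop-1-en-2-yl)-6-(triethylsilyloxy)bicyclo[5.3.0]dec-8-ene-2,4,10-triol (target numbering) | CC[Si](CC)(CC)O[C@H]2CC(C)=C[C@@H](O[Si]4(C(C)(C)C)C(C)(C)C)[C@@]3(C)[C@@H](O4)C[C@@](O)(C(C)=C)[C@H]23
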